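## Retrosynthetic overview
1. The target comes from the 8α,9α-diol, with both tiglates put on last. The diol comes from an acetonide-protected cis-decalone that carries the isopropenyl group masked as a C11 tertiary acetate/alcohol.
2. The 10β-H (cis fusion) comes from hydrogenation of the Δ1(10)-en-2-one. The 8α,9α-diol comes from syn-dihydroxylation of the γ,δ-bond of a 1(10),8-dien-2-one, anti to the 5-methyl and the C7 side chain.
3. The dienone comes from the enone, and the enone from Lewis-acid fragmentation of the C9–C11 cyclobutane bond of a pinane-fused tricyclic enone. This frees ring B and the C7 side chain and leaves C7 untouched.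
4. Ring A comes from an intramolecular aldol condensation (C1–C10) of a 1,5-diketone. The diketone comes from the key intermolecular Mukaiyama–Michael bond C4–C5 between the silyl enol ether of 3-methylnopinone and (E)-pent-3-en-2-one.
5. Ring order: ring B arrives ready-made as the bicyclo[3.1.1]heptanone from (−)-β-pinene (source of C7), ring A is closed second, and the cyclobutane is opened third.

Convention and assumption: eremophilane numbering is used (C2 ketone, C4 CH–Me, C5 quaternary C–Me, C7 side-chain carbon, C8/C9 oxygenated, C10 ring-fusion CH, C11 side-chain carbon), β is the face of the two methyl groups, the target is (4S,5R,7R,8R,9S,10S), and commercial (−)-β-pinene is taken as enantiopure.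

## Route

Step 1
Reactants: 1 (−)-β-pinene
Product: 3 (+)-nopinone [(1R,5S)-6,6-dimethylbicyclo[3.1.1]heptan-2-one], via spiro ozonide 2 (not isolated)
Conditions: O3, CH2Cl2, −78 °C; then Me2S, −78 °C → rt
Reagents that add atoms: ozone, [O-][O+]=O
Why: Ozonolysis (Criegee mechanism) cleaves the only C=C and leaves both bridgehead stereocentres untouched, one of which becomes C7 of the target.

Step 2
Reactants: 3 (+)-nopinone
Product: 5 (1R,3S,5S)-3,6,6-trimethylbicyclo[3.1.1]heptan-2-one (trans-3-methylnopinone; 3-Me anti to the CMe2 bridge), via lithium enolate 4 (not isolated)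
Conditions: LDA (1.05 equiv), THF, −78 °C; MeI, −78 → 0 °C
Reagents that add atoms: iodomethane, CI
Why: Kinetic enolate alkylation: the other α-carbon is a bridgehead, so only the C3 enolate can form, and MeI enters anti to the CMe2 bridge (this centre is planarised again in step 3, so its configuration does not matter).

Step 3
Reactants: 5 trans-3-methylnopinone
Product: 7 (1R,5R)-trimethyl[(3,6,6-trimethylbicyclo[3.1.1]hept-2-en-2-yl)oxy]silane, via lithium enolate 6 (not isolated)
Conditions: LDA (1.2 equiv), THF, −78 → 0 °C; TMSCl, 0 °C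
Reagents that add atoms: chlorotrimethylsilane, C[Si](C)(C)Cl
Why: Enolate O-silylation: with a single enolisable position the tetrasubstituted silyl enol ether forms as one regioisomer and stores the nucleophile for the key step.

Step 4
Reactants: 7 silyl enol ether of 3-methylnopinone; 8 (E)-pent-3-en-2-one
Product: 10 (1R,3R,5R)-3,6,6-trimethyl-3-[(2S)-4-oxopentan-2-yl]bicyclo[3.1.1]heptan-2-one (3-Me syn and side chain anti to the CMe2 bridge), via titanium enolate 9 (not isolated)
Conditions: TiCl4 (1.1 equiv), CH2Cl2, −78 °C; then H2O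
Reagents that add atoms: none
Why: Mukaiyama–Michael addition: the TiCl4-activated enone reaches the enol ether only from the face turned away from the CMe2 bridge, which fixes quaternary C5 (methyl syn to the bridge, hence cis to the later C7 side chain), and the open antiperiplanar transition state of the (E)-enone keeps the two methyl groups anti, which sets C4 as the cis-4,5-dimethyl array after ring closure.

Step 5
Reactants: 10 1,5-diketone
Product: 12 9,11-cycloeremophil-1(10)-en-2-one (4β,5β-dimethyl; CMe2 bridge on the β face between C7 and C9), via ketol 11 (not isolated)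
Conditions: KOH (0.5 equiv), EtOH, reflux
Reagents that add atoms: none
Why: Intramolecular aldol condensation (the ring-closing half of a Robinson annulation): the ring ketone has no enolisable hydrogen, so only the methyl-ketone enolate can close the six-membered ring onto C10 from the side-chain (α) face, and E1cB loss of water gives the enone without touching C4, C5 or C7.

Step 6
Reactants: 12 tricyclic enone
Product: 13 (4β,5β-dimethyl-7β)-eremophila-1,9-diene-2,11-diyl diacetate
Conditions: Zn(OAc)2, BF3·OEt2, Ac2O, 0 °C → rt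
Reagents that add atoms: acetic anhydride, CC(=O)OC(C)=O
Why: Lewis-acid-promoted cyclobutane fragmentation (vinylogous retro-Prins type): O-acylation of the enone lets the strained C9–C11 bond, which overlaps with the π system, break towards the tertiary C11 cation, which acetate captures, so the C7 side chain appears as a masked isopropenyl group with C7 unchanged and cis to the 5-methyl.

Step 7
Reactants: 13 dienol acetate
Product: 14 2-oxoeremophil-1(10)-en-11-yl acetate (4β,5β-dimethyl; 7β side chain)
Conditions: K2CO3 (0.2 equiv), MeOH, 0 °C → rt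
Reagents that add atoms: none
Why: Chemoselective transesterification: the enol ester is cleaved far faster than the hindered tertiary acetate, and the released dienolate is protonated and equilibrated to the conjugated enone.

Step 8
Reactants: 14 enone
Product: 15 2-oxoeremophila-1(10),8-dien-11-yl acetate
Conditions: chloranil (1.3 equiv), t-BuOH, reflux
Reagents that add atoms: none
Why: Quinone dehydrogenation: chloranil abstracts hydride from C8 of the thermodynamic 1,9-dienol and gives the linear dienone under base-free conditions, which matters because H7 is now vinylogously acidic and C11 carries a leaving group.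

Step 9
Reactants: 15 dienone
Product: 16 8α,9α-dihydroxy-2-oxoeremophil-1(10)-en-11-yl acetate
Conditions: OsO4 (5 mol %), NMO, citric acid, acetone–t-BuOH–H2O, rt
Reagents that add atoms: osmium tetroxide (catalytic O carrier), O=[Os](=O)(=O)=O; N-methylmorpholine N-oxide, C[N+]1([O-])CCOCC1; water, O
Why: Upjohn syn-dihydroxylation: the distal C8=C9 bond is the most electron-rich alkene and its β face is closed by the 5-methyl and the C7 side chain, so osmium adds from the α face and sets C8 and C9 together.

Step 10
Reactants: 16 diol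
Product: 17 8α,9α-(isopropylidenedioxy)-2-oxoeremophil-1(10)-en-11-yl acetate
Conditions: Me2C(OMe)2, PPTS (cat.), CH2Cl2, rt
Reagents that add atoms: 2,2-dimethoxypropane, COC(C)(C)OC
Why: Acetonide formation by transketalisation: the cis-diol closes a dioxolane, which stops isomerisation of the γ-hydroxy enone and adds bulk to the α face.

Step 11
Reactants: 17 enone acetonide
Product: 18 8α,9α-(isopropylidenedioxy)-2-oxo-10βH-eremophilan-11-yl acetate (cis-decalone)
Conditions: H2 (1 atm), 10% Pd/C, EtOAc, rt
Reagents that add atoms: none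
Why: Heterogeneous catalytic hydrogenation: ring B sits in a boat to keep the C7 side chain off the axial 5-methyl and its concave α face also carries the dioxolane, so the enone is adsorbed on the β face and receives 10β-H, the cis-decalone normally obtained from 4a-methyl octalones, and no other C=C is present.

Step 12
Reactants: 18 cis-decalone acetate
Product: 19 11-hydroxy-8α,9α-(isopropylidenedioxy)-10βH-eremophilan-2-one
Conditions: NaOMe (0.5 equiv), MeOH, reflux
Reagents that add atoms: none
Why: Zemplén-type transesterification: methoxide removes the tertiary acetate, and the substrate has no base-labile stereocentre because both α-carbons of the ketone are CH2 groups and no β leaving group is present.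

Step 13
Reactants: 19 tertiary alcohol
Product: 21 8α,9α-(isopropylidenedioxy)-10βH-eremophil-11-en-2-one, via chlorosulfite 20 (not isolated)
Conditions: SOCl2 (1.5 equiv), pyridine, −20 → 0 °C
Reagents that add atoms: none
Why: E2 dehydration through the chlorosulfite: the only ring proton available, H7, is axial on the concave α face between axial O9 and C4 and is out of reach of pyridine, so a methyl proton is lost and the 1,1-disubstituted alkene forms.

Step 14
Reactants: 21 isopropenyl acetonide
Product: 22 8α,9α-dihydroxy-10βH-eremophil-11-en-2-one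
Conditions: AcOH–H2O 4:1, 45 °C
Reagents that add atoms: none
Why: Acid-catalysed ketal hydrolysis: aqueous acetic acid frees the cis-diol under conditions too mild to hydrate or shift the isopropenyl group.

Step 15
Reactants: 22 diol; 23 tigloyl chloride (6–8 equiv)
Product: 25 8α,9α-bis(tigloyloxy)-10βH-eremophil-11-en-2-one (CNP0249036.2), via 8-monotiglate 24 (not isolated)
Conditions: DMAP (cat.), pyridine, 60 °C
Reagents that add atoms: none
Why: DMAP-catalysed acylation: the equatorial 8-OH reacts first and the hindered axial 9-OH follows with excess reagent and heat, pyridine instead of a trialkylamine avoids vinylketene-type deconjugation, and the thermodynamically preferred (E)-geometry of the tigloyl groups is kept.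

## Compound list
1 | (−)-β-pinene, (1S,5S)-6,6-dimethyl-2-methylidenebicyclo[3.1.1]heptane | C=C1CC[C@H]2C[C@@H]1C2(C)C | starting material
2 | spiro secondary ozonide of 1 (1,2,4-trioxolane on C2, spiro centre unassigned) | C1OOC2(O1)CC[C@H]3C[C@@H]2C3(C)C | intermediate
3 | (+)-nopinone, (1R,5S)-6,6-dimethylbicyclo[3.1.1]heptan-2-one | O=C1CC[C@H]2C[C@@H]1C2(C)C | intermediate
4 | lithium enolate of 3 | [Li]OC1=CC[C@H]2C[C@@H]1C2(C)C | intermediate
5 | trans-3-methylnopinone, (1R,3S,5S)-3,6,6-trimethylbicyclo[3.1.1]heptan-2-one | O=C1[C@@H](C)C[C@H]2C[C@@H]1C2(C)C | intermediate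
6 | lithium enolate of 5 | [Li]OC1=C(C)C[C@H]2C[C@@H]1C2(C)C | intermediate
7 | (1R,5R)-trimethyl[(3,6,6-trimethylbicyclo[3.1.1]hept-2-en-2-yl)oxy]silane | C[Si](C)(C)OC1=C(C)C[C@H]2C[C@@H]1C2(C)C | intermediate
8 | (E)-pent-3-en-2-one | C/C=C/C(C)=O | starting material
9 | trichlorotitanium enolate of 10 (methyl-ketone side, geometry unassigned) | CC(O[Ti](Cl)(Cl)Cl)=C[C@H](C)[C@@]1(C)C[C@H]2C[C@@H](C1=O)C2(C)C | intermediate
10 | (1R,3R,5R)-3,6,6-trimethyl-3-[(2S)-4-oxopentan-2-yl]bicyclo[3.1.1]heptan-2-one | CC(=O)C[C@H](C)[C@@]1(C)C[C@H]2C[C@@H](C1=O)C2(C)C | intermediate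
11 | 10β-hydroxy-9,11-cycloeremophilan-2-one (cis-fused ketol) | C[C@H]1CC(=O)C[C@]2(O)[C@@H]3C[C@H](C[C@]12C)C3(C)C | intermediate
12 | 9,11-cycloeremophil-1(10)-en-2-one (4β,5β-dimethyl, CMe2 bridge β) | C[C@H]1CC(=O)C=C2[C@@H]3C[C@H](C[C@]12C)C3(C)C | intermediate
13 | eremophila-1,9-diene-2,11-diyl diacetate (4β,5β-dimethyl, 7β side chain) | C[C@H]1CC(OC(C)=O)=CC2=CC[C@H](C[C@]12C)C(C)(C)OC(C)=O | intermediate
14 | 2-oxoeremophil-1(10)-en-11-yl acetate | C[C@H]1CC(=O)C=C2CC[C@H](C[C@]12C)C(C)(C)OC(C)=O | intermediate
15 | 2-oxoeremophila-1(10),8-dien-11-yl acetate | C[C@H]1CC(=O)C=C2C=C[C@H](C[C@]12C)C(C)(C)OC(C)=O | intermediate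
16 | 8α,9α-dihydroxy-2-oxoeremophil-1(10)-en-11-yl acetate | C[C@H]1CC(=O)C=C2[C@H](O)[C@H](O)[C@H](C[C@]12C)C(C)(C)OC(C)=O | intermediate
17 | 8α,9α-(isopropylidenedioxy)-2-oxoeremophil-1(10)-en-11-yl acetate | C[C@H]1CC(=O)C=C2[C@@H]3OC(C)(C)O[C@@H]3[C@H](C[C@]12C)C(C)(C)OC(C)=O | intermediate
18 | 8α,9α-(isopropylidenedioxy)-2-oxo-10βH-eremophilan-11-yl acetate | C[C@H]1CC(=O)C[C@@H]2[C@@H]3OC(C)(C)O[C@@H]3[C@H](C[C@]12C)C(C)(C)OC(C)=O | intermediate
19 | 11-hydroxy-8α,9α-(isopropylidenedioxy)-10βH-eremophilan-2-one | C[C@H]1CC(=O)C[C@@H]2[C@@H]3OC(C)(C)O[C@@H]3[C@H](C[C@]12C)C(C)(C)O | intermediate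
20 | C11 chlorosulfite of 19 | C[C@H]1CC(=O)C[C@@H]2[C@@H]3OC(C)(C)O[C@@H]3[C@H](C[C@]12C)C(C)(C)OS(=O)Cl | intermediate
21 | 8α,9α-(isopropylidenedioxy)-10βH-eremophil-11-en-2-one | C[C@H]1CC(=O)C[C@@H]2[C@@H]3OC(C)(C)O[C@@H]3[C@H](C[C@]12C)C(C)=C | intermediate
22 | 8α,9α-dihydroxy-10βH-eremophil-11-en-2-one | C[C@H]1CC(=O)C[C@@H]2[C@H](O)[C@H](O)[C@H](C[C@]12C)C(C)=C | intermediate
23 | tigloyl chloride, (E)-2-methylbut-2-enoyl chloride | O=C(Cl)/C(C)=C/C | starting material
24 | 9α-hydroxy-8α-tigloyloxy-10βH-eremophil-11-en-2-one | C[C@H]1CC(=O)C[C@@H]2[C@H](O)[C@H](OC(=O)/C(C)=C/C)[C@H](C[C@]12C)C(C)=C | intermediate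
25 | CNP0249036.2, (1S,2R,3R,4aR,5S,8aS)-4a,5-dimethyl-7-oxo-3-(prop-1-en-2-yl)decahydronaphthalene-1,2-diyl bis[(E)-2-methylbut-2-enoate] | C=C(C)[C@H]1C[C@@]2(C)[C@H](CC(=O)C[C@@H]2C)[C@H](OC(=O)/C(C)=C/C)[C@@H]1OC(=O)/C(C)=C/C | target

## Totals and weak points
Total step count: 15. Longest linear sequence: 15 steps (from 1).

**Step 4.** The hindered quaternary bond may form slowly, the C4 selectivity may be low, and TiCl4 may attack the cyclobutane. The fallback sets out from 7 and comes back at 10.
- 7 is added instead to commercial 3-[(E)-but-2-enoyl]-1,3-oxazolidin-2-one. This bidentate acceptor is locked s-cis and is activated by a mild chelating Lewis acid (Sc(OTf)3 or Cu(OTf)2, 10 mol %, CH2Cl2, −20 °C).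
- This gives the crystalline N-acyl oxazolidinone adduct F1, from which the wanted C4 epimer can be recrystallised.
- MeNH(OMe)·HCl/AlMe3 converts it into the Weinreb amide F2.
- MeMgBr (THF, −20 °C) leaves the neopentyl-type ring ketone alone and delivers 10.

**Step 8.** Dehydrogenation of a strained enone may be slow, may give cross-conjugated or over-oxidised material, or may cost the C11 acetate. The fallback sets out from 13, so step 7 is skipped as well, and comes back at 15.
- NBS in buffered aqueous acetone (NaOAc/AcOH, 0 °C) brominates the dienol acetate at its γ-carbon and gives the 9β-bromo enone F3.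
- A short treatment with LiBr/Li2CO3 in DMF (90–100 °C) removes HBr anti across C8–C9.
- This is hydride abstraction replaced by ionic bromination and dehydrobromination. It is kept in reserve because warm carbonate threatens H7.

**Step 11.** The face selectivity at C10 may be poor, and the allylic C9–O bond may be hydrogenolysed. The fallback sets out from 17 and comes back at 18.
- Luche reduction (NaBH4, CeCl3·7H2O, MeOH, −20 °C; hydride from the α face) gives the 2β-allylic alcohol F4.
- Its hydroxyl group binds Crabtree's catalyst ([Ir(cod)(PCy3)(py)]PF6, H2, CH2Cl2) and directs hydrogen to the β face, which gives the saturated 2β-alcohol F5 with 10β-H.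
- Dess–Martin oxidation restores the ketone of 18.

## Further compounds
F1 | step 4 | 3-{(3S)-3-[(1R,3R,5R)-3,6,6-trimethyl-2-oxobicyclo[3.1.1]heptan-3-yl]butanoyl}-1,3-oxazolidin-2-one | O=C1OCCN1C(=O)C[C@H](C)[C@@]2(C)C[C@H]3C[C@@H](C2=O)C3(C)C
F2 | step 4 | (3S)-N-methoxy-N-methyl-3-[(1R,3R,5R)-3,6,6-trimethyl-2-oxobicyclo[3.1.1]heptan-3-yl]butanamide | CON(C)C(=O)C[C@H](C)[C@@]1(C)C[C@H]2C[C@@H](C1=O)C2(C)C
F3 | step 8 | 9β-bromo-2-oxoeremophil-1(10)-en-11-yl acetate | C[C@H]1CC(=O)C=C2[C@@H](Br)C[C@H](C[C@]12C)C(C)(C)OC(C)=O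
F4 | step 11 | 2β-hydroxy-8α,9α-(isopropylidenedioxy)eremophil-1(10)-en-11-yl acetate | C[C@H]1C[C@@H](O)C=C2[C@@H]3OC(C)(C)O[C@@H]3[C@H](C[C@]12C)C(C)(C)OC(C)=O
F5 | step 11 | 2β-hydroxy-8α,9α-(isopropylidenedioxy)-10βH-eremophilan-11-yl acetate | C[C@H]1C[C@@H](O)C[C@@H]2[C@@H]3OC(C)(C)O[C@@H]3[C@H](C[C@]12C)C(C)(C)OC(C)=O
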